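## Structural features

The target is a 1H-isochromen-1-one (isocoumarin): a benzenoid ring A (C4a to C8a) fused to an enol-lactone ring C (C1, O2, C3, C4), with an unbranched pentyl chain at C3, a free hydroxyl at C6 and an aryloxy group at C8. The aryl group, ring B, is bonded through C1' to the ether oxygen and bears a hydroxyl at C2', a methoxyl at C4' and a second pentyl chain at C6'. There is no stereocentre and the ether axis rotates freely, so the problem is one of connectivity and of telling three phenolic oxygens apart. The ether oxygen is flanked by the C2' and C6' substituents on one side and by the peri carbonyl C1 on the other, and both rings are electron-rich, so a direct aryl–aryl ether coupling is the real difficulty. The fragile parts are the enol lactone (opened by hydroxide, and its C3=C4 bond is reducible under hydrogenation) and ring B, a 1,2,4-trioxygenated arene that oxidises easily as its phenolate. The feature exploited is that C1' to C6', with oxygen on C1', C2' and C4' and an alkyl chain on C6', is a folded chain ArO–CH2–CO–CH2–CO–CH2–CO–C5H11. That chain is the open form of a 2-(aryloxymethyl)-6-pentyl-4-pyranone, so the C8–O bond can be made to a primary carbon and ring B closed afterwards between C1' and C6'.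

## Logic of the disconnections

17 to 16: the O6–CH2Ph bond is cut. O6 is the most acidic phenol (para to the lactone carbonyl) and has to be masked while ring B is built and O4' is methylated. The forward removal must spare C3=C4 and the O4' methyl, which calls for Lewis-acid debenzylation and not hydrogenation.

16 to 15: the O4'–CH3 bond is cut, because the ring-forming step delivers O4' as a free phenol. The forward step must distinguish O4' (between two ring CH groups) from O2' (next to the bulky ether). It is therefore run with excess base through the bis-phenoxide, where the less hindered and more basic oxygen should react first.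

15 to 12: the C1'–C6' bond is cut (retro-aldol after formal rehydration), and the resulting 1-aryloxy-2,4,6-triketone is refolded as a 4-pyranone. This removes ring B and the hindered diaryl ether in one stroke and leaves an alkyl aryl ether. The forward step demands aldol closure from C1' and not from the α-methylene of the pentyl chain, reclosure of ring C after its passing saponification, and exclusion of air.

12 to 6 and 11: the O8–CH2 bond is cut, giving two halves of comparable size. The forward step must alkylate the hydrogen-bonded O8 at a primary carbon under conditions the lactone tolerates, with O6 already blocked.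

11 to 10, 9, then 7 and 8: first the benzyl–oxygen bond is cut. This ether must outlast the acid cyclisation, because a free or acid-labile hydroxyl next to C2 of 9 could close onto C4 to a five-membered 3(2H)-furanone instead of the pyranone. Then the pyranone C–O bond is cut (cyclodehydration), then the C2–C3 acyl bond of 9. The forward acylation requires the second deprotonation of 7 at its methyl group and enough dianion to absorb the acidic protons of 9.

6 to 5, 4, 3, then 1 and 2: the O6–benzyl bond is cut (the non-chelated phenol of 5 is the one that alkylates), then both O–CH3 bonds, then the lactone C1–O2 bond, and finally the bond between the benzylic carbon (future C4) and the ketone carbon (future C3). The forward sequence needs lateral metalation of 1 without self-condensation and an acid, not basic, ring closure of 3.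

## Other disconnections considered

Alternative 1: Ring A is cut at C8–C8a and C4a–C5, turning it into a cyclohexadiene and an alkyne; ring C is added later from an ortho-alkynyl benzoate.
- Forward: the ring B phenol 2-(benzyloxy)-4-methoxy-6-pentylphenol A1 would first be made and then joined to a six-membered enone as the vinylogous ester 3-[2-(benzyloxy)-4-methoxy-6-pentylphenoxy]cyclohex-2-en-1-one A2. Kinetic enolisation of enone A2 and O-silylation would give the diene 1-[2-(benzyloxy)-4-methoxy-6-pentylphenoxy]-3-(tert-butyldimethylsilyloxy)cyclohexa-1,3-diene A3. Heating diene A3 with methyl deca-2,4-diynoate A4 should bring about a [4+2] addition at the triple bond of A4 that carries the ester. The bicyclic adduct would then shed ethylene (Alder–Rickert) and leave the benzoate A5, methyl 2-[2-(benzyloxy)-4-methoxy-6-pentylphenoxy]-4-(tert-butyldimethylsilyloxy)-6-(hept-1-yn-1-yl)benzoate. From A5, a 6-endo-dig lactonisation onto the heptynyl group, desilylation and debenzylation would finish.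
- In favour: the two donor oxygens of A3 and the acceptor ester of A4 are matched, so the pattern of ring A should be unambiguous. The C8–O bond is made at the enone carbon of A2 by addition–elimination, which sidesteps the hindered arene coupling as the chosen plan does (equal on this point). The oxygen pattern of ring B is settled in A1, so no late choice between O2' and O4' is needed (better on this point).
- Against: A1 costs about four steps of its own. The diene terminus of A3 that must bond carries the bulky aryloxy group and becomes a fully substituted bridgehead, so the cycloaddition would be slow. Ethylene extrusion needs temperatures at which a silyl dienol ether and a conjugated diynoate are prone to desilylation and polymerisation. The later ring closure of A5 must be 6-endo and not 5-exo.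
- Comparison: a thermal pericyclic cascade replaces an ionic aldol condensation. Regiochemistry is at least as secure, reactivity less so, and the count would be about thirteen steps against eleven.

Alternative 2: Ring C is cut at C4a–C4, C8a–C1 and C1–O2, giving an aryne and a trifluoromethyl diketone.
- Forward: CsF would unmask the aryne from the silyl triflate 5-(benzyloxy)-3-[2-(benzyloxy)-4-methoxy-6-pentylphenoxy]-2-(trimethylsilyl)phenyl trifluoromethanesulfonate A6. C-arylation of the enolate of the diketone 1,1,1-trifluorononane-2,4-dione A7 should occur at C4a, the aryne carbon remote from the C8 aryloxy group. The aryl anion left at C8a would then pick up the trifluoroacetyl group of A7, a net insertion into its C–C bond. Lactonisation of the remaining ketone enolate through oxygen onto that aryl trifluoromethyl ketone, with CF3 leaving as fluoroform, would deliver the isocoumarin A8, 6-(benzyloxy)-8-[2-(benzyloxy)-4-methoxy-6-pentylphenoxy]-3-pentyl-1H-isochromen-1-one. Double debenzylation of A8 would give 17.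
- In favour: ring C is assembled in one flask from A6 and A7 under nearly neutral conditions, one step against the two of the chosen plan (better on this point). The site of nucleophilic attack on a 3-oxygenated aryne is reliable. The lactone never meets hydroxide, and the end-game from A8 needs no site-selective methylation (better on this point).
- Against: the hindered diaryl ether must exist before the aryne step, so the central difficulty is only moved, to a phloroglucinol-type ring with three different oxygen substituents and an ortho silyl group. A6 would need about six or seven steps, including a hindered coupling with A1, and A1 adds four more.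
- Comparison: the aryne step is the more elegant ring C construction, but the plan leaves the hardest bond to conventional coupling and would run to about thirteen or fourteen steps. The chosen plan is better on the key structural problem and on step count.

Alternative 3: Ring A is cut at C4a–C5 and C6–C7, giving a bicyclic bis-pyranone and a two-carbon ketene acetal.
- Forward: the bicyclic dione 4-[2-(benzyloxy)-4-methoxy-6-pentylphenoxy]-7-pentyl-2H,5H-pyrano[4,3-b]pyran-2,5-dione A9 would react through its aryloxy-substituted 2-pyranone half with the ketene acetal 1,1-bis(trimethylsilyloxy)ethene A10. The CH2 carbon of A10 bonds to C4a and its acetal carbon to C7. Extrusion of CO2 and elimination of trimethylsilanol from the adduct would give the isocoumarin A11, 8-[2-(benzyloxy)-4-methoxy-6-pentylphenoxy]-3-pentyl-6-(trimethylsilyloxy)-1H-isochromen-1-one. Desilylation of A11 on work-up and debenzylation would follow.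
- In favour: ring C is present from the start in A9 and is never exposed to strong base. The aryl ether would be made by addition–elimination of A1 on an activated 4-oxygenated pyranone, which avoids the arene coupling (equal on this point). O6 needs no protecting group beyond the silyl ether that A11 carries and loses on work-up (better on this point). Ring B needs no late selective methylation (better on this point).
- Against: A9 contains two fused 2-pyranone dienes, and the one that must react is deactivated by the donating aryloxy group and shielded next to C7. Site selectivity and orientation are therefore both uncertain. The ketene acetal A10 is moisture-sensitive and may add stepwise. A1 still has to be made separately.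
- Comparison: the step count would be about ten or eleven, equal to the chosen plan. The mechanism rests on an inverse-demand cycloaddition whose site selectivity is harder to argue than the direction of the aldol closure in the chosen plan.

Key step: step 9

Remark on the chemistry: the SMILES shows unbranched pentyl chains and no stereogenic element, so no stereocontrol is needed. Compounds 1, 2, 7 and 8 are taken as catalogue chemicals.

## Route

Step 1
Reactants: 1 methyl 2,4-dimethoxy-6-methylbenzoate; 2 methyl hexanoate
Product: 3 methyl 2,4-dimethoxy-6-(2-oxoheptyl)benzoate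
Conditions: 1 (2.1 equiv), LiN(iPr)2 (2.1 equiv), THF, −78 °C; 2 (1.0 equiv), −78 °C; aq. NH4Cl
Reagents that add atoms: none
Why: Lateral (benzylic) lithiation of the ortho-toluate gives a vinylogous ester enolate that is C-acylated by the methyl ester (Claisen-type acylation). The hindered 2,6-disubstituted ester of 1 resists self-condensation at −78 °C, and the second equivalent of anion deprotonates the more acidic ketone 3 and is recovered as 1.

Step 2
Reactants: 3 methyl 2,4-dimethoxy-6-(2-oxoheptyl)benzoate
Product: 4 6,8-dimethoxy-3-pentyl-1H-isochromen-1-one
Conditions: p-TsOH·H2O (0.2 equiv), toluene, reflux, Dean–Stark trap with 4 Å sieves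
Reagents that add atoms: none
Why: Acid-catalysed enol lactonisation: the enol oxygen of the benzylic ketone attacks the neighbouring ester carbonyl (6-exo-trig) and methanol is removed, giving the conjugated isocoumarin. Acid is chosen because base could divert 3 to a naphthalene-1,3-diol by C-acylation.

Step 3
Reactants: 4 6,8-dimethoxy-3-pentyl-1H-isochromen-1-one
Product: 5 6,8-dihydroxy-3-pentyl-1H-isochromen-1-one
Conditions: BBr3 (4 equiv), CH2Cl2, −78 °C to rt; H2O
Reagents that add atoms: none
Why: BBr3 cleavage of both aryl methyl ethers (Lewis acid–base adduct, bromide attack at methyl). The enol lactone should tolerate the reagent and the aqueous quench.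

Step 4
Reactants: 5 6,8-dihydroxy-3-pentyl-1H-isochromen-1-one
Product: 6 6-(benzyloxy)-8-hydroxy-3-pentyl-1H-isochromen-1-one
Conditions: BnBr (1.05 equiv), K2CO3 (1.1 equiv), acetone, rt to 50 °C
Reagents that add atoms: benzyl bromide, BrCc1ccccc1
Why: Williamson etherification with one equivalent of base. The C6 hydroxyl is para to the lactone carbonyl and not hydrogen-bonded, so it is the more acidic and more accessible phenol, whereas the C8 hydroxyl is held in a hydrogen bond to the C1 carbonyl; mono-benzylation should go to O6.

Step 5
Reactants: 7 nonane-2,4-dione; 8 ethyl 2-(benzyloxy)acetate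
Product: 9 1-(benzyloxy)undecane-2,4,6-trione
Conditions: 7 (2.1 equiv), LiN(iPr)2 (4.2 equiv), THF, 0 °C; 8 (1.0 equiv), −78 to 0 °C; 1 M HCl
Reagents that add atoms: none
Why: Claisen-type acylation of the 1,3-dianion of a β-diketone at its terminal carbanion. The second deprotonation of 7 should occur at the C1 methyl and not the C5 methylene, and the excess dianion absorbs the acidic protons of the triketone as it forms.

Step 6
Reactants: 9 1-(benzyloxy)undecane-2,4,6-trione
Product: 10 2-[(benzyloxy)methyl]-6-pentyl-4H-pyran-4-one
Conditions: p-TsOH·H2O (0.1 equiv), toluene, reflux, Dean–Stark trap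
Reagents that add atoms: none
Why: Acid-catalysed cyclodehydration of a 1,3,5-triketone to a 4-pyranone (the enol oxygen of one terminal carbonyl adds to the other, then water is lost). The benzyl ether, stable to these conditions, keeps the C1 oxygen from closing onto C4 to a five-membered furanone.

Step 7
Reactants: 10 2-[(benzyloxy)methyl]-6-pentyl-4H-pyran-4-one
Product: 11 2-(hydroxymethyl)-6-pentyl-4H-pyran-4-one
Conditions: BCl3 (3 equiv), CH2Cl2, −78 to 0 °C; MeOH, then aq. NaHCO3
Reagents that add atoms: none
Why: Lewis-acid cleavage of a benzyl alkyl ether. BCl3 first binds the basic pyranone carbonyl, which disfavours ionisation at the ring-side CH2–O bond, so chloride should attack the benzylic carbon; hydrogenolysis is avoided because it could cut the pyranylmethyl C–O bond or reduce the ring.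

Step 8
Reactants: 6 6-(benzyloxy)-8-hydroxy-3-pentyl-1H-isochromen-1-one; 11 2-(hydroxymethyl)-6-pentyl-4H-pyran-4-one
Product: 12 6-(benzyloxy)-8-[(4-oxo-6-pentyl-4H-pyran-2-yl)methoxy]-3-pentyl-1H-isochromen-1-one
Conditions: PPh3 (1.5 equiv), DIAD (1.5 equiv), THF, 0 °C to rt
Reagents that add atoms: none
Why: Mitsunobu etherification: the primary pyranylmethyl alcohol is activated as its alkoxyphosphonium salt and displaced (SN2 at CH2) by the phenoxide of 6, an ortho-acyl phenol acidic enough to protonate the betaine. The congested C8–O bond is thus formed at an unhindered primary carbon and the lactone sees no strong base.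

Step 9
Reactants: 12 6-(benzyloxy)-8-[(4-oxo-6-pentyl-4H-pyran-2-yl)methoxy]-3-pentyl-1H-isochromen-1-one
Product: 15 6-(benzyloxy)-8-(2,4-dihydroxy-6-pentylphenoxy)-3-pentyl-1H-isochromen-1-one, via triketone keto acid 13 (not isolated), via resorcinol keto acid 14 (not isolated)
Conditions: Ba(OH)2·8H2O (8 equiv), degassed H2O/1,4-dioxane 1:1, 90 °C, argon; 2 M HCl to pH 1, 0 °C, EtOAc extraction; crude, p-TsOH·H2O (0.1 equiv), toluene, 90 °C
Reagents that add atoms: water, O (taken up as hydroxide; one of its oxygens may remain in the C1 carbonyl or at O2', while an equal number of oxygens leave as water)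
Why: Attack of hydroxide at either α-carbon (C2 or C6) of the 4-pyranone, a vinylogous ester, unlocks the heterocycle as the polyanion of the 1-aryloxy-2,4,6-triketone 13, while the same medium saponifies the enol lactone of ring C to a keto carboxylate; this is the classical base-induced conversion of 2,6-disubstituted 4-pyranones into resorcinols through their triketones. The terminal methylene C1', activated by the C2' carbonyl and by the aryloxy oxygen, attacks the pentyl ketone carbon C6' in a 6-(enolendo)-exo-trig aldol addition, a favoured mode of closure, and loss of water with enolisation of the C2' and C4' carbonyls gives the aromatic ring B of 14 irreversibly. No stereocentre is formed. The selectivity needed is the direction of the aldol: closure from the α-methylene of the pentyl chain onto the C2' carbonyl would give an isomeric 4-butyl-5-(aryloxymethyl)resorcinol. The inductive effect of the aryloxy group makes C1'–H the more acidic terminal position, as the ester does in the related closure of 3,5,7-triketo esters to orsellinates, and the reversible aldol equilibria should drain through the aromatisation that starts from C1'. Acidification protonates the carboxylate, and under mild acid catalysis the ketone enol oxygen O2 recloses on C1 by 6-exo-trig acyl substitution with loss of water, restoring ring C. Air is excluded because the 1,2,4-trioxygenated phenolate of ring B is easily oxidised; the benzyl ether and the alkyl aryl ether are inert to hydroxide.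

Step 10
Reactants: 15 6-(benzyloxy)-8-(2,4-dihydroxy-6-pentylphenoxy)-3-pentyl-1H-isochromen-1-one
Product: 16 6-(benzyloxy)-8-(2-hydroxy-4-methoxy-6-pentylphenoxy)-3-pentyl-1H-isochromen-1-one
Conditions: Cs2CO3 (3 equiv), degassed DMF, 0 °C, 30 min; MeI (1.0 equiv), 0 °C
Reagents that add atoms: iodomethane, CI
Why: Williamson O-methylation run with excess base through the bis-phenoxide, so that the relative acidity of the two phenols does not decide the site. O4' lies between two ring CH groups and is the more basic phenoxide, whereas O2' is ortho to the bulky ether and ion-paired near the ether and lactone oxygens, so the single equivalent of MeI should go to O4'.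

Step 11
Reactants: 16 6-(benzyloxy)-8-(2-hydroxy-4-methoxy-6-pentylphenoxy)-3-pentyl-1H-isochromen-1-one
Product: 17 6-hydroxy-8-(2-hydroxy-4-methoxy-6-pentylphenoxy)-3-pentyl-1H-isochromen-1-one
Conditions: BCl3 (3 equiv), pentamethylbenzene (3 equiv), CH2Cl2, −78 °C; MeOH, then H2O
Reagents that add atoms: none
Why: Lewis-acid debenzylation of an aryl benzyl ether with a non-Lewis-basic cation scavenger. At −78 °C the non-chelated O4' methyl ether and the diaryl ether should survive, and the C3=C4 bond of ring C, which hydrogenolysis could saturate, is not at risk.

## Compound list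

1 | methyl 2,4-dimethoxy-6-methylbenzoate | COC(=O)c1c(C)cc(OC)cc1OC | starting material
2 | methyl hexanoate | CCCCCC(=O)OC | starting material
3 | methyl 2,4-dimethoxy-6-(2-oxoheptyl)benzoate | CCCCCC(=O)Cc1cc(OC)cc(OC)c1C(=O)OC | intermediate
4 | 6,8-dimethoxy-3-pentyl-1H-isochromen-1-one | CCCCCc1cc2cc(OC)cc(OC)c2c(=O)o1 | intermediate
5 | 6,8-dihydroxy-3-pentyl-1H-isochromen-1-one | CCCCCc1cc2cc(O)cc(O)c2c(=O)o1 | intermediate
6 | 6-(benzyloxy)-8-hydroxy-3-pentyl-1H-isochromen-1-one | CCCCCc1cc2cc(OCc3ccccc3)cc(O)c2c(=O)o1 | intermediate
7 | nonane-2,4-dione | CCCCCC(=O)CC(C)=O | starting material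
8 | ethyl 2-(benzyloxy)acetate | CCOC(=O)COCc1ccccc1 | starting material
9 | 1-(benzyloxy)undecane-2,4,6-trione | CCCCCC(=O)CC(=O)CC(=O)COCc1ccccc1 | intermediate
10 | 2-[(benzyloxy)methyl]-6-pentyl-4H-pyran-4-one | CCCCCc1cc(=O)cc(COCc2ccccc2)o1 | intermediate
11 | 2-(hydroxymethyl)-6-pentyl-4H-pyran-4-one | CCCCCc1cc(=O)cc(CO)o1 | intermediate
12 | 6-(benzyloxy)-8-[(4-oxo-6-pentyl-4H-pyran-2-yl)methoxy]-3-pentyl-1H-isochromen-1-one | CCCCCc1cc2cc(OCc3ccccc3)cc(OCc3cc(=O)cc(CCCCC)o3)c2c(=O)o1 | intermediate
13 | 4-(benzyloxy)-2-(2-oxoheptyl)-6-[(2,4,6-trioxoundecyl)oxy]benzoic acid | CCCCCC(=O)Cc1cc(OCc2ccccc2)cc(OCC(=O)CC(=O)CC(=O)CCCCC)c1C(=O)O | intermediate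
14 | 4-(benzyloxy)-2-(2,4-dihydroxy-6-pentylphenoxy)-6-(2-oxoheptyl)benzoic acid | CCCCCC(=O)Cc1cc(OCc2ccccc2)cc(Oc2c(O)cc(O)cc2CCCCC)c1C(=O)O | intermediate
15 | 6-(benzyloxy)-8-(2,4-dihydroxy-6-pentylphenoxy)-3-pentyl-1H-isochromen-1-one | CCCCCc1cc2cc(OCc3ccccc3)cc(Oc3c(O)cc(O)cc3CCCCC)c2c(=O)o1 | intermediate
16 | 6-(benzyloxy)-8-(2-hydroxy-4-methoxy-6-pentylphenoxy)-3-pentyl-1H-isochromen-1-one | CCCCCc1cc2cc(OCc3ccccc3)cc(Oc3c(O)cc(OC)cc3CCCCC)c2c(=O)o1 | intermediate
17 | 6-hydroxy-8-(2-hydroxy-4-methoxy-6-pentylphenoxy)-3-pentyl-1H-isochromen-1-one | CCCCCc1cc2cc(O)cc(Oc3c(O)cc(OC)cc3CCCCC)c2c(=O)o1 | target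

## Step count and least certain steps

Total: 11 steps. Longest linear sequence: 8 steps (steps 1 to 4, then 8 to 11, from 1); the pyranone branch from 7 is 7 steps.

Step 9 (key step). The triketone may close from the wrong terminus (the pentyl-side methylene attacking the C2' carbonyl), hydroxide may fragment it by retro-Claisen cleavage before it cyclises, or the ring B phenolate may autoxidise. All three follow from holding an unsymmetrical, electron-rich polyketone in hot alkali. The fallback gives up the ring construction and makes the ether by cross-coupling; it sets out from 6 and returns at 17. Phenol 6 with Tf2O and pyridine should give 6-(benzyloxy)-1-oxo-3-pentyl-1H-isochromen-8-yl trifluoromethanesulfonate F1, an aryl triflate activated by the ortho carbonyl. Separately, commercial 5-pentylbenzene-1,3-diol would be formylated (POCl3, DMF; Vilsmeier–Haack) to 2,4-dihydroxy-6-pentylbenzaldehyde F2. Methylation of the non-chelated para hydroxyl (MeI, K2CO3, acetone) would give 2-hydroxy-4-methoxy-6-pentylbenzaldehyde F3, and benzylation (BnBr, K2CO3, DMF) would give 2-(benzyloxy)-4-methoxy-6-pentylbenzaldehyde F4. Baeyer–Villiger oxidation and formate hydrolysis (mCPBA, CH2Cl2; KOH, MeOH/H2O) would convert this aldehyde into 2-(benzyloxy)-4-methoxy-6-pentylphenol F5. Palladium-catalysed C–O coupling of the triflate with this phenol (Pd(OAc)2, 2-di-tert-butylphosphino-2',4',6'-triisopropylbiphenyl, K3PO4, toluene, 100 °C) should give 6-(benzyloxy)-8-[2-(benzyloxy)-4-methoxy-6-pentylphenoxy]-3-pentyl-1H-isochromen-1-one F6. Double debenzylation under the conditions of step 11 would give 17. This sequence meets the steric hindrance head-on, which is why it is the reserve and not the plan.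

Step 10. The methylation may show poor site selectivity between O4' and O2', or run on to the dimethyl ether, because the two phenoxides differ only moderately in reactivity towards a small electrophile. The fallback uses a bulky silyl group, whose steric discrimination is far larger; it sets out from 15 and returns at 17. Compound 15 with TIPSCl and imidazole in DMF should give 6-(benzyloxy)-8-{2-hydroxy-6-pentyl-4-[(triisopropylsilyl)oxy]phenoxy}-3-pentyl-1H-isochromen-1-one F7. Benzylation of the remaining O2' (BnBr, K2CO3, acetone) would give 6-(benzyloxy)-8-{2-(benzyloxy)-6-pentyl-4-[(triisopropylsilyl)oxy]phenoxy}-3-pentyl-1H-isochromen-1-one F8. Bu4NF in THF would then free 6-(benzyloxy)-8-[2-(benzyloxy)-4-hydroxy-6-pentylphenoxy]-3-pentyl-1H-isochromen-1-one F9. MeI and K2CO3 would give 6-(benzyloxy)-8-[2-(benzyloxy)-4-methoxy-6-pentylphenoxy]-3-pentyl-1H-isochromen-1-one F6, the same dibenzyl ether as above. BCl3 and pentamethylbenzene would remove both benzyl groups to give 17.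

Step 8. Alkylation of the hydrogen-bonded, peri-hindered C8 phenol may be slow, so that the activated alcohol is consumed by N-alkylation of the reduced azodicarboxylate. The fallback separates activation from substitution; it sets out from 11 and returns at 12. Alcohol 11 with CBr4 and PPh3 (Appel reaction) should give 2-(bromomethyl)-6-pentyl-4H-pyran-4-one F10, which would alkylate the potassium phenoxide of 6 (K2CO3, DMF, rt) to give 12.

Step 5. Proton transfer from the α-position of ester 8 to the strongly basic dianion may compete with acylation, and the acidic product consumes base. The fallback replaces the Claisen-type acylation by an aldol addition and an oxidation; it sets out from 7 and returns at 9. The dianion of 7 with 2-(benzyloxy)acetaldehyde at −78 °C should give racemic 1-(benzyloxy)-2-hydroxyundecane-4,6-dione F11, whose secondary alcohol would be oxidised with Dess–Martin periodinane (NaHCO3, CH2Cl2) to 9.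

Step 1. The benzylic anion may enolise 2 instead of adding to it, and some self-condensation of 1 may occur, leading to low conversion. The fallback is the homophthalic acid route; it sets out from 1 and returns at 4. Lateral lithiation of 1 and carboxylation with CO2 should give 2-[3,5-dimethoxy-2-(methoxycarbonyl)phenyl]acetic acid F12. Saponification (KOH, aq. EtOH, reflux) would give 2-(carboxymethyl)-4,6-dimethoxybenzoic acid F13. Heating this diacid with hexanoyl chloride at about 200 °C would give 4 directly by acylation, lactonisation and decarboxylation.

## Further compounds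

F1 | step 9 | 6-(benzyloxy)-1-oxo-3-pentyl-1H-isochromen-8-yl trifluoromethanesulfonate | CCCCCc1cc2cc(OCc3ccccc3)cc(OS(=O)(=O)C(F)(F)F)c2c(=O)o1
F2 | step 9 | 2,4-dihydroxy-6-pentylbenzaldehyde | CCCCCc1cc(O)cc(O)c1C=O
F3 | step 9 | 2-hydroxy-4-methoxy-6-pentylbenzaldehyde | CCCCCc1cc(OC)cc(O)c1C=O
F4 | step 9 | 2-(benzyloxy)-4-methoxy-6-pentylbenzaldehyde | CCCCCc1cc(OC)cc(OCc2ccccc2)c1C=O
F5 | step 9 | 2-(benzyloxy)-4-methoxy-6-pentylphenol | CCCCCc1cc(OC)cc(OCc2ccccc2)c1O
F6 | step 9 | 6-(benzyloxy)-8-[2-(benzyloxy)-4-methoxy-6-pentylphenoxy]-3-pentyl-1H-isochromen-1-one | CCCCCc1cc2cc(OCc3ccccc3)cc(Oc3c(OCc4ccccc4)cc(OC)cc3CCCCC)c2c(=O)o1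
F7 | step 10 | 6-(benzyloxy)-8-{2-hydroxy-6-pentyl-4-[(triisopropylsilyl)oxy]phenoxy}-3-pentyl-1H-isochromen-1-one | CCCCCc1cc2cc(OCc3ccccc3)cc(Oc3c(O)cc(O[Si](C(C)C)(C(C)C)C(C)C)cc3CCCCC)c2c(=O)o1
F8 | step 10 | 6-(benzyloxy)-8-{2-(benzyloxy)-6-pentyl-4-[(triisopropylsilyl)oxy]phenoxy}-3-pentyl-1H-isochromen-1-one | CCCCCc1cc2cc(OCc3ccccc3)cc(Oc3c(OCc4ccccc4)cc(O[Si](C(C)C)(C(C)C)C(C)C)cc3CCCCC)c2c(=O)o1
F9 | step 10 | 6-(benzyloxy)-8-[2-(benzyloxy)-4-hydroxy-6-pentylphenoxy]-3-pentyl-1H-isochromen-1-one | CCCCCc1cc2cc(OCc3ccccc3)cc(Oc3c(OCc4ccccc4)cc(O)cc3CCCCC)c2c(=O)o1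
F10 | step 8 | 2-(bromomethyl)-6-pentyl-4H-pyran-4-one | CCCCCc1cc(=O)cc(CBr)o1
F11 | step 5 | 1-(benzyloxy)-2-hydroxyundecane-4,6-dione (racemic) | CCCCCC(=O)CC(=O)CC(O)COCc1ccccc1
F12 | step 1 | 2-[3,5-dimethoxy-2-(methoxycarbonyl)phenyl]acetic acid | COC(=O)c1c(CC(=O)O)cc(OC)cc1OC
F13 | step 1 | 2-(carboxymethyl)-4,6-dimethoxybenzoic acid | OC(=O)Cc1cc(OC)cc(OC)c1C(=O)O
A1 | alternative 1 | 2-(benzyloxy)-4-methoxy-6-pentylphenol | CCCCCc1cc(OC)cc(OCc2ccccc2)c1O
A2 | alternative 1 | 3-[2-(benzyloxy)-4-methoxy-6-pentylphenoxy]cyclohex-2-en-1-one | CCCCCc1cc(OC)cc(OCc2ccccc2)c1OC1=CC(=O)CCC1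
A3 | alternative 1 | 1-[2-(benzyloxy)-4-methoxy-6-pentylphenoxy]-3-(tert-butyldimethylsilyloxy)cyclohexa-1,3-diene | CCCCCc1cc(OC)cc(OCc2ccccc2)c1OC1=CC(O[Si](C)(C)C(C)(C)C)=CCC1
A4 | alternative 1 | methyl deca-2,4-diynoate | CCCCCC#CC#CC(=O)OC
A5 | alternative 1 | methyl 2-[2-(benzyloxy)-4-methoxy-6-pentylphenoxy]-4-(tert-butyldimethylsilyloxy)-6-(hept-1-yn-1-yl)benzoate | CCCCCC#Cc1cc(O[Si](C)(C)C(C)(C)C)cc(Oc2c(OCc3ccccc3)cc(OC)cc2CCCCC)c1C(=O)OC
A6 | alternative 2 | 5-(benzyloxy)-3-[2-(benzyloxy)-4-methoxy-6-pentylphenoxy]-2-(trimethylsilyl)phenyl trifluoromethanesulfonate | CCCCCc1cc(OC)cc(OCc2ccccc2)c1Oc1cc(OCc2ccccc2)cc(OS(=O)(=O)C(F)(F)F)c1[Si](C)(C)C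
A7 | alternative 2 | 1,1,1-trifluorononane-2,4-dione | CCCCCC(=O)CC(=O)C(F)(F)F
A8 | alternative 2 | 6-(benzyloxy)-8-[2-(benzyloxy)-4-methoxy-6-pentylphenoxy]-3-pentyl-1H-isochromen-1-one | CCCCCc1cc2cc(OCc3ccccc3)cc(Oc3c(OCc4ccccc4)cc(OC)cc3CCCCC)c2c(=O)o1
A9 | alternative 3 | 4-[2-(benzyloxy)-4-methoxy-6-pentylphenoxy]-7-pentyl-2H,5H-pyrano[4,3-b]pyran-2,5-dione | CCCCCc1cc2oc(=O)cc(Oc3c(OCc4ccccc4)cc(OC)cc3CCCCC)c2c(=O)o1
A10 | alternative 3 | 1,1-bis(trimethylsilyloxy)ethene | C=C(O[Si](C)(C)C)O[Si](C)(C)C
A11 | alternative 3 | 8-[2-(benzyloxy)-4-methoxy-6-pentylphenoxy]-3-pentyl-6-(trimethylsilyloxy)-1H-isochromen-1-one | CCCCCc1cc2cc(O[Si](C)(C)C)cc(Oc3c(OCc4ccccc4)cc(OC)cc3CCCCC)c2c(=O)o1
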